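## Retrosynthetic overview

1. The ester comes from isovaleryl transfer onto the (R)-α-hydroxy enone; the enone C=O comes from allylic oxidation of a 1',2'-diol; the isopropenyl group comes from dehydration of a CMe2OH group.
2. The key disconnection is C8–C1': a visible-light/nickel coupling of 8-iodo-6,7-dimethoxycoumarin with a dioxolanyl α-oxy radical, released with loss of acetone from a C2-symmetric bis(carbinol) made from D-tartrate acetonide.
3. The remaining tartrate-derived ring carbon directs the aryl group trans across the dioxolane, which fixes C1' as R. That directing carbon later becomes the C2' ketone.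
4. No ring is built: the coumarin bicycle comes intact from scopoletin, and the dioxolane is bought with the tartrate and removed in step 6.

Assumption: the single stereocentre is R (read from the SMILES), and scopoletin and dimethyl 2,3-O-isopropylidene-D-tartrate are taken as catalogue items.

## Route

Step 1
Reactants: 1 scopoletin (7-hydroxy-6-methoxy-2H-chromen-2-one)
Product: 2 7-hydroxy-8-iodo-6-methoxy-2H-chromen-2-one
Conditions: I2 (1.05 equiv), KI, 25% aq. NH3, 0 °C to rt; then dilute HCl
Reagents that add atoms: iodine, II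
Why: Electrophilic aromatic substitution (phenoxide-directed ortho-iodination) can only go to C8, because the other ortho position (C6) carries OMe and the para position is the ring fusion.

Step 2
Reactants: 2 7-hydroxy-8-iodo-6-methoxy-2H-chromen-2-one
Product: 3 8-iodo-6,7-dimethoxy-2H-chromen-2-one
Conditions: MeI (1.5 equiv), K2CO3 (1.5 equiv), acetone, 56 °C
Reagents that add atoms: iodomethane, CI
Why: Williamson ether synthesis on the acidic 7-OH; the lactone and the aryl iodide are inert to carbonate.

Step 3
Reactants: 4 dimethyl (4S,5S)-2,2-dimethyl-1,3-dioxolane-4,5-dicarboxylate (acetonide of dimethyl D-tartrate)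
Product: 5 2,2'-[(4S,5S)-2,2-dimethyl-1,3-dioxolane-4,5-diyl]di(propan-2-ol)
Conditions: MeMgBr (5 equiv), THF, 0 °C to rt; then aq. NH4Cl
Reagents that add atoms: methylmagnesium bromide, C[Mg]Br
Why: Double Grignard addition to each ester gives the C2-symmetric bis(tertiary carbinol); both bought stereocentres are kept, as in the preparation of tartrate-derived tetra-substituted diols.

Step 4
Reactants: 5 2,2'-[(4S,5S)-2,2-dimethyl-1,3-dioxolane-4,5-diyl]di(propan-2-ol) (3 equiv, excess recovered); 3 8-iodo-6,7-dimethoxy-2H-chromen-2-one (1 equiv)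
Product: 8 8-[(4R,5S)-5-(2-hydroxypropan-2-yl)-2,2-dimethyl-1,3-dioxolan-4-yl]-6,7-dimethoxy-2H-chromen-2-one, via alkoxyl radical 6 (not isolated), via dioxolan-4-yl radical 7 (not isolated)
Conditions: 9-mesityl-10-methylacridinium perchlorate (5 mol%), NiBr2(dtbbpy) (10 mol%; dtbbpy = 4,4'-di-tert-butyl-2,2'-bipyridine), 2,4,6-collidine (2 equiv), degassed MeCN, 450 nm LEDs, 25 °C
Reagents that add atoms: none
Why: Proposed new method: the excited acridinium and collidine remove an electron and a proton together from a tertiary O–H of 5 (the pair is strong enough for a roughly 105 kcal/mol O–H bond) to give alkoxyl radical 6; 6 undergoes fast β-scission to acetone and the α-oxygen-stabilised radical 7; zerovalent nickel adds oxidatively to aryl iodide 3, captures 7, and the resulting aryl(alkyl) trivalent nickel species reductively eliminates on the face opposite the bulky CMe2OH neighbour, so the new C8–C1' bond is trans and C1' is R; the two carbinol arms of 5 are homotopic, so either gives the same product, and the excess of 5 limits a second cleavage; the closest known reaction types are the acridinium/nickel ring-opening arylation of tertiary cycloalkanols by proton-coupled electron transfer and the decarboxylative arylation of α-oxy acids, neither shown for an acyclic, acetone-extruding tartrate carbinol.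

Step 5
Reactants: 8 8-[(4R,5S)-5-(2-hydroxypropan-2-yl)-2,2-dimethyl-1,3-dioxolan-4-yl]-6,7-dimethoxy-2H-chromen-2-one
Product: 9 8-[(4R,5R)-2,2-dimethyl-5-(prop-1-en-2-yl)-1,3-dioxolan-4-yl]-6,7-dimethoxy-2H-chromen-2-one
Conditions: Burgess reagent (2 equiv), toluene, 60 °C
Reagents that add atoms: none
Why: Burgess dehydration (syn elimination of the sulfamate) should take one of six methyl hydrogens in preference to the single ring C–H next to oxygen, as in dehydrations of other α-alkoxy tertiary carbinols to isopropenyl ethers; no stereocentre is touched (the descriptor change at C5 is only a priority change).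

Step 6
Reactants: 9 8-[(4R,5R)-2,2-dimethyl-5-(prop-1-en-2-yl)-1,3-dioxolan-4-yl]-6,7-dimethoxy-2H-chromen-2-one
Product: 10 8-[(1R,2R)-1,2-dihydroxy-3-methylbut-3-en-1-yl]-6,7-dimethoxy-2H-chromen-2-one
Conditions: AcOH/H2O 4:1, 40 °C
Reagents that add atoms: none
Why: Acid-catalysed acetal hydrolysis cleaves the ketal C–O bonds through the 2-propyl oxocarbenium ion, not the benzylic C1'–O bond, so C1' stays R.

Step 7
Reactants: 10 8-[(1R,2R)-1,2-dihydroxy-3-methylbut-3-en-1-yl]-6,7-dimethoxy-2H-chromen-2-one
Product: 11 8-[(1R)-1-hydroxy-3-methyl-2-oxobut-3-en-1-yl]-6,7-dimethoxy-2H-chromen-2-one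
Conditions: activated MnO2 (15 equiv), CH2Cl2, rt, stopped at full conversion of 10
Reagents that add atoms: none
Why: MnO2 allylic oxidation should favour the 2'-carbinol, whose C–H can align with the isopropenyl π system, over the benzylic 1'-carbinol, which is flanked by two ortho oxygen substituents and cannot easily reach the geometry needed; this removes the directing stereocentre and leaves C1' untouched.

Step 8
Reactants: 11 8-[(1R)-1-hydroxy-3-methyl-2-oxobut-3-en-1-yl]-6,7-dimethoxy-2H-chromen-2-one
Product: 12 (1R)-1-(6,7-dimethoxy-2-oxo-2H-chromen-8-yl)-3-methyl-2-oxobut-3-en-1-yl 3-methylbutanoate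
Conditions: (iBuCO)2O (1.5 equiv), pyridine (3 equiv), DMAP (0.1 equiv), CH2Cl2, −10 to 0 °C
Reagents that add atoms: 3-methylbutanoic anhydride, CC(C)CC(=O)OC(=O)CC(C)C
Why: DMAP-catalysed acyl transfer to the secondary alcohol does not break the C1'–O bond, so R is retained; the weak amine base and low temperature are chosen to avoid enolisation of the acidic C1'–H.

## Compound list

1 | scopoletin (7-hydroxy-6-methoxy-2H-chromen-2-one) | COc1cc2ccc(=O)oc2cc1O | starting material
2 | 7-hydroxy-8-iodo-6-methoxy-2H-chromen-2-one | COc1cc2ccc(=O)oc2c(I)c1O | intermediate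
3 | 8-iodo-6,7-dimethoxy-2H-chromen-2-one | COc1cc2ccc(=O)oc2c(I)c1OC | intermediate
4 | dimethyl (4S,5S)-2,2-dimethyl-1,3-dioxolane-4,5-dicarboxylate | CC1(C)O[C@H](C(=O)OC)[C@@H](C(=O)OC)O1 | starting material
5 | 2,2'-[(4S,5S)-2,2-dimethyl-1,3-dioxolane-4,5-diyl]di(propan-2-ol) | CC1(C)O[C@H](C(C)(C)O)[C@@H](C(C)(C)O)O1 | intermediate
6 | 2-[(4S,5S)-5-(2-hydroxypropan-2-yl)-2,2-dimethyl-1,3-dioxolan-4-yl]propan-2-yloxyl radical (formed and consumed in step 4) | CC1(C)O[C@H](C(C)(C)O)[C@@H](C(C)(C)[O])O1 | intermediate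
7 | (5S)-5-(2-hydroxypropan-2-yl)-2,2-dimethyl-1,3-dioxolan-4-yl radical (formed and consumed in step 4) | CC1(C)O[C@H](C(C)(C)O)[CH]O1 | intermediate
8 | 8-[(4R,5S)-5-(2-hydroxypropan-2-yl)-2,2-dimethyl-1,3-dioxolan-4-yl]-6,7-dimethoxy-2H-chromen-2-one (trans) | CC1(C)O[C@H](C(C)(C)O)[C@@H](c2c(OC)c(OC)cc3ccc(=O)oc23)O1 | intermediate
9 | 8-[(4R,5R)-2,2-dimethyl-5-(prop-1-en-2-yl)-1,3-dioxolan-4-yl]-6,7-dimethoxy-2H-chromen-2-one (trans) | CC1(C)O[C@H](C(C)=C)[C@@H](c2c(OC)c(OC)cc3ccc(=O)oc23)O1 | intermediate
10 | 8-[(1R,2R)-1,2-dihydroxy-3-methylbut-3-en-1-yl]-6,7-dimethoxy-2H-chromen-2-one | O[C@H](C(C)=C)[C@@H](c1c(OC)c(OC)cc2ccc(=O)oc12)O | intermediate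
11 | 8-[(1R)-1-hydroxy-3-methyl-2-oxobut-3-en-1-yl]-6,7-dimethoxy-2H-chromen-2-one | C=C(C)C(=O)[C@H](O)c1c(OC)c(OC)cc2ccc(=O)oc12 | intermediate
12 | (1R)-1-(6,7-dimethoxy-2-oxo-2H-chromen-8-yl)-3-methyl-2-oxobut-3-en-1-yl 3-methylbutanoate | C=C(C)C(=O)[C@H](OC(=O)CC(C)C)c1c(OC)c(OC)cc2ccc(=O)oc12 | target

## Step count and risks

Total steps: 8. Longest linear sequence: 7 (steps 1, 2, 4, 5, 6, 7, 8; step 3 is a one-step side branch).

The three steps most likely to fail:

**Step 4 (the proposed new coupling).** The alkoxyl-radical route may be slow, or the hindered aryl(alkyl)nickel species may not eliminate. The fallback uses known chemistry; it sets out from 4 (with 3) and comes back at 8. Diester 4 is half-saponified (KOH 1.0 equiv, MeOH, 0 °C) to the half-ester (4S,5S)-5-(methoxycarbonyl)-2,2-dimethyl-1,3-dioxolane-4-carboxylic acid F1. Excess MeMgBr (THF, 0 °C; the carboxylate is protected as its magnesium salt) turns the remaining ester into (4S,5S)-5-(2-hydroxypropan-2-yl)-2,2-dimethyl-1,3-dioxolane-4-carboxylic acid F2. F2 and 3 are then joined by the established iridium/nickel photoredox decarboxylative arylation of α-oxy acids ([Ir(dF(CF3)ppy)2(dtbbpy)]PF6, NiCl2(dme), dtbbpy, Cs2CO3, DMF, 450 nm). This passes through the same radical 7 and gives the same trans product 8.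

**Step 7 (which carbinol is oxidised).** MnO2 may attack the benzylic alcohol as well, or cleave the diol. The fallback sets out from 10 and comes back at 12, bypassing 11; it replaces oxidation selectivity by steric differentiation. TBSCl/imidazole (DMF, 0 °C) silylates the less hindered allylic 2'-OH to give 8-[(1R,2R)-2-{[tert-butyl(dimethyl)silyl]oxy}-1-hydroxy-3-methylbut-3-en-1-yl]-6,7-dimethoxy-2H-chromen-2-one F3. Isovaleric anhydride/pyridine/DMAP acylates the benzylic OH to give (1R,2R)-2-{[tert-butyl(dimethyl)silyl]oxy}-1-(6,7-dimethoxy-2-oxo-2H-chromen-8-yl)-3-methylbut-3-en-1-yl 3-methylbutanoate F4. HF·pyridine (THF, 0 °C; acidic, to suppress acyl migration) gives (1R,2R)-1-(6,7-dimethoxy-2-oxo-2H-chromen-8-yl)-2-hydroxy-3-methylbut-3-en-1-yl 3-methylbutanoate F5. F5 is oxidised at once with Dess–Martin periodinane (CH2Cl2, rt) to 12.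

**Step 8 (acylating a hindered, enolisable α-hydroxy ketone).** Amine bases may erode the ee or the reaction may stall. The fallback sets out from 11 and comes back at 12, and uses a base-free acylating species instead of base-mediated acyl transfer. Isopropylketene is generated in the flask by visible-light Wolff rearrangement of 1-diazo-3-methylbutan-2-one (450 nm, CH2Cl2, rt; the coumarin does not absorb there) and adds to the hydroxyl of 11 to give the 3-methylbutanoate directly. No new compound is isolated on the way.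

## Further compounds

F1 | step 4 | (4S,5S)-5-(methoxycarbonyl)-2,2-dimethyl-1,3-dioxolane-4-carboxylic acid | CC1(C)O[C@H](C(=O)OC)[C@@H](C(=O)O)O1
F2 | step 4 | (4S,5S)-5-(2-hydroxypropan-2-yl)-2,2-dimethyl-1,3-dioxolane-4-carboxylic acid | CC1(C)O[C@H](C(C)(C)O)[C@@H](C(=O)O)O1
F3 | step 7 | 8-[(1R,2R)-2-{[tert-butyl(dimethyl)silyl]oxy}-1-hydroxy-3-methylbut-3-en-1-yl]-6,7-dimethoxy-2H-chromen-2-one | CC(C)(C)[Si](C)(C)O[C@H](C(C)=C)[C@@H](c1c(OC)c(OC)cc2ccc(=O)oc12)O
F4 | step 7 | (1R,2R)-2-{[tert-butyl(dimethyl)silyl]oxy}-1-(6,7-dimethoxy-2-oxo-2H-chromen-8-yl)-3-methylbut-3-en-1-yl 3-methylbutanoate | CC(C)(C)[Si](C)(C)O[C@H](C(C)=C)[C@@H](c1c(OC)c(OC)cc2ccc(=O)oc12)OC(=O)CC(C)C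
F5 | step 7 | (1R,2R)-1-(6,7-dimethoxy-2-oxo-2H-chromen-8-yl)-2-hydroxy-3-methylbut-3-en-1-yl 3-methylbutanoate | O[C@H](C(C)=C)[C@@H](c1c(OC)c(OC)cc2ccc(=O)oc12)OC(=O)CC(C)C
F0 | step 8 | none | none
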